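The carbocycle is cut across C4a–C8a and C7–C8 (isochromene numbering: O2, C1, C3 to C8a). Its C6 ketone, flanked by the C7 tertiary carbinol and the C4a=C5 double bond, is the ring-opened form of a 7-oxanorbornene. Both bonds are therefore made by one endo Diels–Alder reaction between a 2-methyl-3-silyloxy-5-alkynylfuran (C4a, C5, C6, C7; its ring oxygen becomes the C7 hydroxyl) and a (Z)-3-aroyloxypropenal that already carries the orsellinate (C8, C8a, C1). This sets C7, C8 and C8a at once under a chiral oxazaborolidinium catalyst. Fluoride then opens the oxygen bridge to the enone, and the C1 hydroxyl closes the pyran ring onto the enynone.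

Key step: step 9

Assumption: the (S) catalyst of step 9 is taken to give the enantiomer drawn; should the facial sense with this Z-configured enal be the opposite, the (R) catalyst would be used with nothing else changed. The lactate centre is erased in step 8, so racemic ethyl lactate would serve equally.

Step 1
Reactants: 1 orsellinic acid (2,4-dihydroxy-6-methylbenzoic acid)
Product: 3 2,4-bis[(tert-butyldimethylsilyl)oxy]-6-methylbenzoic acid, via silyl ester 2 (not isolated)
Conditions: TBSCl, imidazole, DMF, rt; then AcOH, THF, H2O, rt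
Reagents that add atoms: tert-butyldimethylsilyl chloride CC(C)(C)[Si](C)(C)Cl
Why: Silylation with TBSCl and imidazole caps both phenols and the acid, and aqueous acetic acid then hydrolyses only the far more labile silyl ester, which should leave the aryl silyl ethers intact.

Step 2
Reactants: 3 2,4-bis[(tert-butyldimethylsilyl)oxy]-6-methylbenzoic acid; 4 tert-butyldimethyl(prop-2-yn-1-yloxy)silane
Product: 5 (Z)-3-[(tert-butyldimethylsilyl)oxy]prop-1-en-1-yl 2,4-bis[(tert-butyldimethylsilyl)oxy]-6-methylbenzoate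
Conditions: [RuCl2(p-cymene)]2 (1 mol%), P(4-ClC6H4)3, DMAP (cat.), toluene, 60 °C
Reagents that add atoms: none
Why: Ruthenium-catalysed anti-Markovnikov hydro-oxycarbonylation of a terminal alkyne (carboxylate attack on a ruthenium vinylidene) should give the Z enol ester, and because only the carboxylate oxygen acts as nucleophile the hindered 2,6-disubstituted acid is esterified without an acyl-transfer step.

Step 3
Reactants: 5 (Z)-3-[(tert-butyldimethylsilyl)oxy]prop-1-en-1-yl 2,4-bis[(tert-butyldimethylsilyl)oxy]-6-methylbenzoate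
Product: 6 (Z)-3-hydroxyprop-1-en-1-yl 2,4-bis[(tert-butyldimethylsilyl)oxy]-6-methylbenzoate
Conditions: PPTS (cat.), MeOH, 0 °C to rt
Reagents that add atoms: none
Why: Acid-catalysed methanolysis should remove the primary alkyl silyl ether much faster than the two aryl silyl ethers, and the hindered benzoate should resist acyl shift to the freed hydroxyl.

Step 4
Reactants: 6 (Z)-3-hydroxyprop-1-en-1-yl 2,4-bis[(tert-butyldimethylsilyl)oxy]-6-methylbenzoate
Product: 7 (Z)-3-oxoprop-1-en-1-yl 2,4-bis[(tert-butyldimethylsilyl)oxy]-6-methylbenzoate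
Conditions: Dess–Martin periodinane, NaHCO3, CH2Cl2, 0 °C
Reagents that add atoms: none
Why: Buffered Dess–Martin oxidation should convert the Z allylic alcohol into the Z enal without the acid that could isomerise the donor–acceptor double bond; the enal is used at once.

Step 5
Reactants: 8 ethyl (S)-lactate
Product: 10 (S)-4-ethoxy-5-methylfuran-2(5H)-one, via acyl ylide 9 (not isolated)
Conditions: Ph3P=C=C=O, PhCO2H (cat.), toluene, 110 °C
Reagents that add atoms: (triphenylphosphoranylidene)ketene O=C=C=P(c1ccccc1)(c1ccccc1)c1ccccc1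
Why: The hydroxyl adds to the cumulated ylide and the resulting ester ylide olefinates the neighbouring ester carbonyl (domino addition and intramolecular Wittig reaction) to close the tetronate ring; the lactate centre is carried along unchanged.

Step 6
Reactants: 11 (E)-but-2-enal (crotonaldehyde)
Product: 12 (3E)-1,1-dibromopenta-1,3-diene
Conditions: CBr4, PPh3, CH2Cl2, 0 °C
Reagents that add atoms: carbon tetrabromide BrC(Br)(Br)Br
Why: Corey–Fuchs dibromo-olefination of the aldehyde should add the future C4 carbon without touching the E double bond.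

Step 7
Reactants: 12 (3E)-1,1-dibromopenta-1,3-diene; 10 (S)-4-ethoxy-5-methylfuran-2(5H)-one
Product: 15 (S)-2-methyl-5-[(E)-pent-3-en-1-yn-1-yl]furan-3(2H)-one, via lithium acetylide 13 (not isolated), via lactol 14 (not isolated)
Conditions: n-BuLi (2 equiv), THF, −78 to 0 °C; CeCl3, −78 °C; then 10, −78 °C; then 1 M HCl, THF, rt
Reagents that add atoms: water O
Why: The second stage of the Corey–Fuchs sequence gives the acetylide, whose cerium derivative should add 1,2 to the lactone carbonyl of the vinylogous carbonate instead of removing the C5 hydrogen, and aqueous acid then hydrolyses the enol ether and dehydrates the lactol to the 3(2H)-furanone (carbonyl transposition of the Stork–Danheiser type).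

Step 8
Reactants: 15 (S)-2-methyl-5-[(E)-pent-3-en-1-yn-1-yl]furan-3(2H)-one
Product: 16 triisopropyl({2-methyl-5-[(E)-pent-3-en-1-yn-1-yl]furan-3-yl}oxy)silane
Conditions: TIPSOTf, Et3N, CH2Cl2, 0 °C
Reagents that add atoms: triisopropylsilyl trifluoromethanesulfonate CC(C)[Si](OS(=O)(=O)C(F)(F)F)(C(C)C)C(C)C
Why: Soft enolisation and O-silylation of the ketone removes the C2 hydrogen and should give the aromatic 3-silyloxyfuran, which erases the lactate-derived centre.

Step 9
Reactants: 7 (Z)-3-oxoprop-1-en-1-yl 2,4-bis[(tert-butyldimethylsilyl)oxy]-6-methylbenzoate; 16 triisopropyl({2-methyl-5-[(E)-pent-3-en-1-yn-1-yl]furan-3-yl}oxy)silane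
Product: 18 (1S,2R,3S,4R)-3-(hydroxymethyl)-1-methyl-4-[(E)-pent-3-en-1-yn-1-yl]-6-[(triisopropylsilyl)oxy]-7-oxabicyclo[2.2.1]hept-5-en-2-yl 2,4-bis[(tert-butyldimethylsilyl)oxy]-6-methylbenzoate (ester and hydroxymethyl both endo), via aldehyde cycloadduct 17 (not isolated)
Conditions: (S)-diphenylprolinol-derived B-(2-methylphenyl)oxazaborolidine·Tf2NH (20 mol%), CH2Cl2, −78 °C; then NaBH4, MeOH, −78 to −20 °C
Reagents that add atoms: none
Why: The oxazaborolidinium ion binds the formyl oxygen of 7 and the silyloxyfuran 16 adds across the enal C=C in a concerted, asynchronous normal-demand [4+2] cycloaddition in which C7–C8 bonding runs ahead of C4a–C8a bonding; the closest known reaction type is the cationic-oxazaborolidine-catalysed Diels–Alder reaction of furans and of 2-silyloxydienes with acrylic dienophiles. The carbocycle C4a–C5–C6–C7–C8–C8a is closed by this suprafacial union of the 4π and 2π partners, and the furan oxygen is left as the one-atom bridge of a 7-oxabicyclo[2.2.1]heptene. The cis relation of the C8 ester and the C8a carbon substituent is copied from the Z geometry of 7, their position anti to the oxygen bridge (and so trans to the later C7 hydroxyl) should come from the endo transition state favoured by the boron-bound formyl group, and the absolute configuration of C7, C8 and C8a comes from the catalyst shielding one face of the bound enal, while C4a is a temporary centre erased in step 10. The regiochemistry needed is secured by the 3-silyloxy group, which makes C7 the nucleophilic terminus, and by the formyl group, which makes C8 the electrophilic carbon. The step also needs addition to C=C and not to C=O and retention of the Z geometry, for which the low temperature and the concerted course are relied on, and the adduct is reduced in the same flask because such furan–enal adducts can revert or epimerise, NaBH4 reducing only the aldehyde to the C1 alcohol beside the hindered ester and the silyl enol ether.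

Step 10
Reactants: 18 (1S,2R,3S,4R)-3-(hydroxymethyl)-1-methyl-4-[(E)-pent-3-en-1-yn-1-yl]-6-[(triisopropylsilyl)oxy]-7-oxabicyclo[2.2.1]hept-5-en-2-yl 2,4-bis[(tert-butyldimethylsilyl)oxy]-6-methylbenzoate
Product: 20 (7S,8R,8aS)-7-hydroxy-7-methyl-6-oxo-3-[(E)-prop-1-en-1-yl]-6,7,8,8a-tetrahydro-1H-isochromen-8-yl 2,4-dihydroxy-6-methylbenzoate, via enynone 19 (not isolated)
Conditions: Bu4NF, THF, −40 to 0 °C; then AcOH
Reagents that add atoms: none
Why: Fluoride cleaves the silyl enol ether to the C6 enolate, which should expel the bridging oxygen from C4a (E1cB opening of a 7-oxanorbornanone) to give the C4a=C5 enone and the C7 tertiary hydroxyl, after which the C1 hydroxyl adds to the δ-carbon C3 of the enynone in a 6-endo-dig oxa-Michael reaction to close the pyran ring while the same reagent removes both aryl silyl ethers; no stereocentre is formed and C7, C8 and C8a are not touched.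

Compound list
1 | orsellinic acid (2,4-dihydroxy-6-methylbenzoic acid) | Cc1cc(O)cc(O)c1C(=O)O | starting material
2 | tert-butyldimethylsilyl 2,4-bis[(tert-butyldimethylsilyl)oxy]-6-methylbenzoate | Cc1cc(O[Si](C)(C)C(C)(C)C)cc(O[Si](C)(C)C(C)(C)C)c1C(=O)O[Si](C)(C)C(C)(C)C | intermediate
3 | 2,4-bis[(tert-butyldimethylsilyl)oxy]-6-methylbenzoic acid | Cc1cc(O[Si](C)(C)C(C)(C)C)cc(O[Si](C)(C)C(C)(C)C)c1C(=O)O | intermediate
4 | tert-butyldimethyl(prop-2-yn-1-yloxy)silane | C#CCO[Si](C)(C)C(C)(C)C | starting material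
5 | (Z)-3-[(tert-butyldimethylsilyl)oxy]prop-1-en-1-yl 2,4-bis[(tert-butyldimethylsilyl)oxy]-6-methylbenzoate | Cc1cc(O[Si](C)(C)C(C)(C)C)cc(O[Si](C)(C)C(C)(C)C)c1C(=O)O/C=C\CO[Si](C)(C)C(C)(C)C | intermediate
6 | (Z)-3-hydroxyprop-1-en-1-yl 2,4-bis[(tert-butyldimethylsilyl)oxy]-6-methylbenzoate | Cc1cc(O[Si](C)(C)C(C)(C)C)cc(O[Si](C)(C)C(C)(C)C)c1C(=O)O/C=C\CO | intermediate
7 | (Z)-3-oxoprop-1-en-1-yl 2,4-bis[(tert-butyldimethylsilyl)oxy]-6-methylbenzoate | Cc1cc(O[Si](C)(C)C(C)(C)C)cc(O[Si](C)(C)C(C)(C)C)c1C(=O)O/C=C\C=O | intermediate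
8 | ethyl (S)-lactate | CCOC(=O)[C@H](C)O | starting material
9 | ethyl (S)-2-{[(triphenylphosphoranylidene)acetyl]oxy}propanoate | CCOC(=O)[C@H](C)OC(=O)C=P(c1ccccc1)(c1ccccc1)c1ccccc1 | intermediate
10 | (S)-4-ethoxy-5-methylfuran-2(5H)-one | C[C@@H]1OC(=O)C=C1OCC | intermediate
11 | (E)-but-2-enal (crotonaldehyde) | C/C=C/C=O | starting material
12 | (3E)-1,1-dibromopenta-1,3-diene | C/C=C/C=C(Br)Br | intermediate
13 | lithium (E)-pent-3-en-1-yn-1-ide | [Li]C#C/C=C/C | intermediate
14 | (5S)-4-ethoxy-5-methyl-2-[(E)-pent-3-en-1-yn-1-yl]-2,5-dihydrofuran-2-ol (both C2 epimers) | C/C=C/C#CC1(O)C=C(OCC)[C@H](C)O1 | intermediate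
15 | (S)-2-methyl-5-[(E)-pent-3-en-1-yn-1-yl]furan-3(2H)-one | C/C=C/C#CC1=CC(=O)[C@H](C)O1 | intermediate
16 | triisopropyl({2-methyl-5-[(E)-pent-3-en-1-yn-1-yl]furan-3-yl}oxy)silane | C/C=C/C#Cc1cc(O[Si](C(C)C)(C(C)C)C(C)C)c(C)o1 | intermediate
17 | (1S,2R,3S,4S)-3-formyl-1-methyl-4-[(E)-pent-3-en-1-yn-1-yl]-6-[(triisopropylsilyl)oxy]-7-oxabicyclo[2.2.1]hept-5-en-2-yl 2,4-bis[(tert-butyldimethylsilyl)oxy]-6-methylbenzoate (ester and formyl both endo) | C[C@@]12O[C@@](C#C/C=C/C)(C=C1O[Si](C(C)C)(C(C)C)C(C)C)[C@@H](C=O)[C@H]2OC(=O)c3c(C)cc(O[Si](C)(C)C(C)(C)C)cc3O[Si](C)(C)C(C)(C)C | intermediate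
18 | (1S,2R,3S,4R)-3-(hydroxymethyl)-1-methyl-4-[(E)-pent-3-en-1-yn-1-yl]-6-[(triisopropylsilyl)oxy]-7-oxabicyclo[2.2.1]hept-5-en-2-yl 2,4-bis[(tert-butyldimethylsilyl)oxy]-6-methylbenzoate (ester and hydroxymethyl both endo) | C[C@@]12O[C@@](C#C/C=C/C)(C=C1O[Si](C(C)C)(C(C)C)C(C)C)[C@@H](CO)[C@H]2OC(=O)c3c(C)cc(O[Si](C)(C)C(C)(C)C)cc3O[Si](C)(C)C(C)(C)C | intermediate
19 | (1R,2S,6S)-2-hydroxy-6-(hydroxymethyl)-2-methyl-3-oxo-5-[(E)-pent-3-en-1-yn-1-yl]cyclohex-4-en-1-yl 2,4-dihydroxy-6-methylbenzoate | C/C=C/C#CC1=CC(=O)[C@@](C)(O)[C@H](OC(=O)c2c(C)cc(O)cc2O)[C@@H]1CO | intermediate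
20 | (7S,8R,8aS)-7-hydroxy-7-methyl-6-oxo-3-[(E)-prop-1-en-1-yl]-6,7,8,8a-tetrahydro-1H-isochromen-8-yl 2,4-dihydroxy-6-methylbenzoate | C/C=C/C1=CC2=CC(=O)[C@@](C)(O)[C@H](OC(=O)c3c(C)cc(O)cc3O)[C@@H]2CO1 | target

Total step count: 10. Longest linear sequence: 6 steps (1, 2, 3, 4, 9, 10).

Steps most likely to fail

Step 9. What may go wrong: loss of the Z geometry of the Lewis-acid-bound enal, 1,2-addition of the silyl enol ether to the formyl group in place of cycloaddition, or poor facial control. The fallback changes the dienophile to one that binds its catalyst at two points. It sets out from 7, which is oxidised (NaClO2, NaH2PO4, 2-methylbut-2-ene) to (Z)-3-({2,4-bis[(tert-butyldimethylsilyl)oxy]-6-methylbenzoyl}oxy)prop-2-enoic acid F1. This acid is converted through its pivalic mixed anhydride (t-BuCOCl, Et3N, then 1,3-oxazolidin-2-one, LiCl) into 3-[(Z)-3-({2,4-bis[(tert-butyldimethylsilyl)oxy]-6-methylbenzoyl}oxy)prop-2-enoyl]-1,3-oxazolidin-2-one F2. Cycloaddition of F2 with furan 16 under Cu(SbF6)2 and (S,S)-tert-butyl-bis(oxazoline) (divalent copper chelating the imide, no free formyl group, CH2Cl2, −78 °C) should give the endo imide cycloadduct F3. Reduction of the imide with LiBH4 brings the route back at alcohol 18.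

Step 10. What may go wrong: base-induced loss of the C8 carboxylate through the extended enolate at C8a, epimerisation at C8a, or incomplete ring closure under fluoride. The fallback avoids base and sets out from 18. HF·pyridine in THF and pyridine removes the three silyl groups, the freed enol opens the bridge, and enynone 19 is isolated. Ph3PAuNTf2 (monovalent gold) then effects the 6-endo-dig hydroalkoxylation, which is polarised by the enone, and the route is back at 20. No new compound is made.

Step 7. What may go wrong: removal of the C5 hydrogen of the tetronate by the acetylide, or sluggish addition to the vinylogous carbonate. The fallback builds the furanone by acylative ring closure and sets out from 12. Acetylide 13 made from 12 is carboxylated with CO2 to (E)-hex-4-en-2-ynoic acid F4. F4 is esterified (DCC, DMAP) with 3-hydroxybutan-2-one to 3-oxobutan-2-yl (E)-hex-4-en-2-ynoate F5. LiN(SiMe3)2 in THF at −78 °C should bring about intramolecular Claisen acylation of the methyl ketone enolate to the hemiketal 5-hydroxy-2-methyl-5-[(E)-pent-3-en-1-yn-1-yl]dihydrofuran-3(2H)-one F6. Dehydration (TsOH, toluene) returns the route at furanone 15, here as the racemate, which is immaterial because step 8 erases that centre.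

Further compounds
F1 | step 9 | (Z)-3-({2,4-bis[(tert-butyldimethylsilyl)oxy]-6-methylbenzoyl}oxy)prop-2-enoic acid | Cc1cc(O[Si](C)(C)C(C)(C)C)cc(O[Si](C)(C)C(C)(C)C)c1C(=O)O/C=C\C(=O)O
F2 | step 9 | 3-[(Z)-3-({2,4-bis[(tert-butyldimethylsilyl)oxy]-6-methylbenzoyl}oxy)prop-2-enoyl]-1,3-oxazolidin-2-one | Cc1cc(O[Si](C)(C)C(C)(C)C)cc(O[Si](C)(C)C(C)(C)C)c1C(=O)O/C=C\C(=O)N1CCOC1=O
F3 | step 9 | (1S,2R,3S,4S)-1-methyl-3-[(2-oxo-1,3-oxazolidin-3-yl)carbonyl]-4-[(E)-pent-3-en-1-yn-1-yl]-6-[(triisopropylsilyl)oxy]-7-oxabicyclo[2.2.1]hept-5-en-2-yl 2,4-bis[(tert-butyldimethylsilyl)oxy]-6-methylbenzoate (ester and imide both endo) | C[C@@]12O[C@@](C#C/C=C/C)(C=C1O[Si](C(C)C)(C(C)C)C(C)C)[C@@H](C(=O)N3CCOC3=O)[C@H]2OC(=O)c4c(C)cc(O[Si](C)(C)C(C)(C)C)cc4O[Si](C)(C)C(C)(C)C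
F0 | step 10 | none | none
F4 | step 7 | (E)-hex-4-en-2-ynoic acid | C/C=C/C#CC(=O)O
F5 | step 7 | 3-oxobutan-2-yl (E)-hex-4-en-2-ynoate | C/C=C/C#CC(=O)OC(C)C(C)=O
F6 | step 7 | 5-hydroxy-2-methyl-5-[(E)-pent-3-en-1-yn-1-yl]dihydrofuran-3(2H)-one | C/C=C/C#CC1(O)CC(=O)C(C)O1
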